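All runs stem from a simulated flask from invented constants, noise included.

- Late in the epsilon run the target is still climbing, 29% at 90.0 min and 35% at 120 min, so I read the end figure as rate summed over time and not as a ceiling, since the second substrate, the limiting reagent, is charged at 0.900 equiv.

common to all: free enzyme 0.013 mol%
- epsilon: starting material 0.17 M; second substrate 0.90 equiv; run made earlier
- zeta: starting material 0.11 M; second substrate 0.90 equiv; run made earlier
- eta: starting material 0.26 M; second substrate 0.90 equiv; run made earlier
- Thursday's: starting material 0.17 M (fed, over 1.5 h); second substrate 0.900 equiv; all else is in the flask from the start; the feed brings no volume worth counting; time 2.0 h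
- Monday's: starting material 0.17 M; second substrate 0.900 equiv (fed, over 1.5 h); all else is in the flask from the start; the feed brings no volume worth counting; time 2.0 h
- Wednesday's: starting material 0.17 M; second substrate 0.900 equiv; everything together at the start; time 2.0 h
- Tuesday's: starting material 0.17 M; second substrate 0.900 equiv (in portions, 3, over 1.5 h); first portion at the start, last at 1.5 h; time 2.0 h

epsilon run (percent of the starting material charged)

| time / min | target / % |
|---|---|
| 6.00 | 4 |
| 20.0 | 10 |
| 30.0 | 13 |
| 50.0 | 21 |
| 80.0 | 29 |
| 90.0 | 29 |
| 120 | 35 |

zeta run (percent of the starting material charged)

| time / h | target / % |
|---|---|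
| 0.333 | 8 |
| 0.667 | 14 |
| 1.00 | 17 |
| 1.33 | 22 |
| 1.50 | 23 |
| 2.00 | 28 |
| 2.50 | 30 |

eta run (percent of the starting material charged)

| time / h | target / % |
|---|---|
| 0.333 | 12 |
| 0.667 | 20 |
| 1.00 | 30 |
| 1.33 | 33 |
| 1.50 | 38 |
| 2.00 | 42 |
| 2.50 | 43 |

(readings scatter by 1.5 percentage points)

1. the flask that comes out highest in amount of target, in percent of the starting material charged, or "all alike" when all lie within 1.5 percentage points (Thursday's / Monday's / Wednesday's / Tuesday's / all alike)
2. target at the end, in percent of the starting material charged, Thursday's
3. target at the end, in percent of the starting material charged, Monday's
4. target at the end, in percent of the starting material charged, Wednesday's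
5. target at the end, in percent of the starting material charged, Tuesday's



- Wednesday's is the epsilon recipe, so I put it at 35%.
- For the other flasks I use the dosed share: the part of a charge that has entered, averaged over the run and counted before any reaction. 62.5% is its value for a steady feed, and Tuesday's portions give 62.5% too.
- So Thursday's has on average 0.106 M of starting material fed in, counted before any reaction, close to the zeta run's 0.11 M; but its second substrate and free enzyme stand from the start at 1.55 times zeta's charges, so zeta resembles it in that one amount, and a figure taken from zeta is rough.
- Zeta reads lower than epsilon, 28% at 2.00 h, with its starting material, second substrate and free enzyme each charged lower, and Thursday's has its whole starting material fed in at the end of its feed, at 1.5 h.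
- Carrying the straight line through zeta and epsilon a little past zeta to that mean, which lies below the span of the two runs, I commit to 27.6% for each dosed flask.
- The mean has an error: from zeta to epsilon the reading gains 7 percentage points over 0.0600 M, from epsilon to eta 7 points over 0.0900 M, so as read the readings bend and a mean reads somewhat high.
- The forecast names Wednesday's, with 35% there against 27% for Thursday's, 26% for Monday's and 28% for Tuesday's, saying “Feeding holds one substrate low early”; unlike my single figure, it separates the dosed flasks.
- The flasks give 33.4% for Wednesday's, 28.1% for Monday's, 27.7% for Tuesday's and 24.8% for Thursday's, so Wednesday's comes out highest. With its feed shortened to 0.450 h, Thursday's has a dosed share of 88.8%, which reads 32.8%, and that flask ends at 30.8%.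

    starting material + free enzyme ⇌ first complex (K = 18.0 /M, k = 9080 /M/min)
    first complex → loaded enzyme + first product (k = 152 /min)
    second complex → free enzyme + target (k = 472 /min)
    target → over-reaction product (k = 0.00537 /min)
    free enzyme ⇌ dormant form (K = 2.77, k = 0.0427 /min)
    second substrate + loaded enzyme ⇌ second complex (K = 1.37 /M, k = 20900 /M/min)

- Thursday's step from starting material and free enzyme to first complex has 14% of its turnover behind it at 0.400 h, and its second-substrate step reaches half of its turnover at 1.11 h, with the feed running to 1.5 h. At 2.00 h Thursday's holds 24.8% target, 7.97% over-reaction product and 32.2% of its catalyst as dormant form.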